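**Retrosynthetic overview**
1. The last events are O-demethylation and an sp3–sp3 Suzuki–Miyaura union (C2'–C3') of a 2-vinylchroman with a C14 bromide. That bromide comes from (R)-citronellyl bromide and (S)-3-bromo-2-methylpropan-1-ol (C5'–C6' bond), which bring in C8' and C4'.
2. The chroman is traced back to a chroman-4-one-2-carboxylate: C4 is carried as a ketone and C1' as an ester, both adjusted after the ring is made.
3. Key disconnection: C2–C3 and O1–C8a are cut together, giving the enol silane of an ortho-fluoroacetophenone and methyl pyruvate. Forward, a copper–bis(oxazoline)-catalyzed Mukaiyama aldol sets C2 and a fluoride-relayed SNAr closes the ring in the same flask.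
4. Enabling feature: C4, the benzylic carbon of the pyran ring on ring-fusion carbon C4a, lies ortho to the oxygen-bearing carbon C8a of the benzene ring. At the ketone level it makes C3 an enolsilane nucleophile and activates the C8a–F bond for addition–elimination; the 1,2-dicarbonyl of pyruvate (future C2 and C1') gives two-point binding to the chiral catalyst.
5. Ring order: the benzene ring is bought (4-fluoro-3-methylanisole); the pyran ring (O1–C2–C3–C4–C4a–C8a) is the only ring formed, in step 3.

Key step: step 3

Remark on the chemistry: chroman numbering (O1, C2, C3, C4, C4a, C5–C8, C8a; side chain C1'–C13') is used. The target is read as (2R,4'R,8'S); 8'S is the spatial arrangement of 8'R in a saturated tocopherol side chain, because the 11',12' double bond reverses the CIP order at C8'. The phenol is carried as its methyl ether; (S,S)-t-Bu-box is 2,2'-(propane-2,2-diyl)bis[(4S)-4-tert-butyl-4,5-dihydro-1,3-oxazole].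

**Route**

Step 1
Reactants: 1 4-fluoro-3-methylanisole; 2 N-methoxy-N-methylacetamide
Product: 4 1-(2-fluoro-5-methoxy-3-methylphenyl)ethan-1-one, via aryllithium 3 (not isolated)
Conditions: n-BuLi, PMDTA, THF, −75 °C; then 2, −75 → 0 °C; H2O
Reagents that add atoms: none
Why: Directed ortho-metalation in which the PMDTA-saturated lithium base removes the most acidic ring proton, the one next to fluorine rather than those next to the methoxy group, followed by acylation of the aryllithium with the N-methoxy-N-methylamide, which stops at the ketone stage.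

Step 2
Reactants: 4 1-(2-fluoro-5-methoxy-3-methylphenyl)ethan-1-one
Product: 5 {[1-(2-fluoro-5-methoxy-3-methylphenyl)ethenyl]oxy}trimethylsilane
Conditions: Me3SiOTf, Et3N, CH2Cl2, 0 °C
Reagents that add atoms: trimethylsilyl trifluoromethanesulfonate, C[Si](C)(C)OS(=O)(=O)C(F)(F)F
Why: Silyl enol ether formation by soft enolization of a methyl ketone with a single enolizable position, so only one enol silane can form.

Step 3
Reactants: 5 {[1-(2-fluoro-5-methoxy-3-methylphenyl)ethenyl]oxy}trimethylsilane; 6 methyl pyruvate
Product: 9 methyl (2S)-6-methoxy-2,8-dimethyl-4-oxochromane-2-carboxylate, via silyl aldol adduct 7 (not isolated), via tertiary alkoxide 8 (not isolated)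
Conditions: [Cu((S,S)-t-Bu-box)](OTf)2 (10 mol %), THF, −78 °C; then Bu4NF (1.2 equiv), DMF, −40 → 25 °C; AcOH quench
Reagents that add atoms: none
Why: Methyl pyruvate binds the chiral divalent copper Lewis acid through both carbonyl oxygens, enolsilane 5 adds through an open transition state to the unshielded si face of the ketone to form C2–C3 (Mukaiyama aldol) and silyl transfer releases 7; fluoride then unmasks tertiary alkoxide 8, which adds to C8a ortho to the C4 ketone and expels fluoride through an anionic σ-adduct to form O1–C8a (SNAr), the expelled fluoride desilylating the next molecule of 7 as a fluoride relay. The closest known reaction types are the Cu(OTf)2–bis(oxazoline)-catalyzed enantioselective addition of enolsilanes to pyruvate esters and the intramolecular SNAr etherification of ortho-fluoroaryl ketones; together they mirror the aldol–cyclization route from 1-alkoxy-3-silyloxydienes and carbonyl compounds to dihydropyranones, with the C8a–F bond of the arene in the role of the vinylogous ester. The pyran ring closes by a six-membered addition–elimination at sp2 carbon C8a, formally 6-endo-trig with respect to the C8a=C4a–C4=O unit. The new stereocenter C2 is set by the catalyst alone (the tert-butyl groups of the (S,S) ligand should block the re face), giving the 2S ester, which corresponds to 2R in the target because the ester carbon becomes C1'. The step needs enantioface control, secured by two-point binding of the 1,2-dicarbonyl, and ring closure faster than retro-aldol cleavage or loss of silanolate to an enone, secured by ortho-acyl activation of C8a, the intramolecular six-membered geometry, the silicon-selective fluoride trigger and the low temperature.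

Step 4
Reactants: 9 methyl (2S)-6-methoxy-2,8-dimethyl-4-oxochromane-2-carboxylate
Product: 10 methyl (2S)-6-methoxy-2,8-dimethylchromane-2-carboxylate
Conditions: Et3SiH, CF3CO2H, 25 → 55 °C
Reagents that add atoms: none
Why: Ionic hydrogenation reduces the aryl ketone to CH2 through a benzylic cation stabilized by the ortho ring oxygen O1, while the non-enolizable ester, the aryl ethers and the quaternary C2 center are untouched.

Step 5
Reactants: 10 methyl (2S)-6-methoxy-2,8-dimethylchromane-2-carboxylate
Product: 11 (2S)-6-methoxy-2,8-dimethylchromane-2-carbaldehyde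
Conditions: i-Bu2AlH, CH2Cl2, −78 °C; aq. KNaC4H4O6
Reagents that add atoms: none
Why: Partial ester reduction with i-Bu2AlH should stop at the aldehyde because the aluminium hemiacetal, chelated by the α ring oxygen, persists at −78 °C, and the α-quaternary aldehyde cannot epimerize.

Step 6
Reactants: 11 (2S)-6-methoxy-2,8-dimethylchromane-2-carbaldehyde; 12 methyltriphenylphosphonium bromide
Product: 14 (2S)-2-ethenyl-6-methoxy-2,8-dimethylchromane, via ylide 13 (not isolated)
Conditions: KOt-Bu, THF, 0 → 25 °C
Reagents that add atoms: none
Why: Wittig methylenation of a non-enolizable aldehyde by the unstabilized ylide supplies side-chain carbon C2' without touching the C2 stereocenter.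

Step 7
Reactants: 15 (6R)-8-bromo-2,6-dimethyloct-2-ene [(R)-citronellyl bromide]; 16 (2S)-3-bromo-2-methylpropan-1-ol
Product: 19 (2R,6S)-2,6,10-trimethylundec-9-en-1-ol, via Grignard reagent 17 (not isolated), via magnesium alkoxide 18 (not isolated)
Conditions: 15, Mg, THF; 16, MeMgCl (1.0 equiv), THF, −30 °C; combine, Li2CuCl4 (5 mol %), −20 → 20 °C; aq. NH4Cl
Reagents that add atoms: none
Why: Copper-catalyzed sp3–sp3 cross-coupling of a primary Grignard reagent with a primary alkyl bromide, the hydroxyl being masked in the flask as its chloromagnesium alkoxide, joins the two chiral-pool pieces at non-stereogenic carbons so that both methyl-bearing stereocenters are carried over unchanged.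

Step 8
Reactants: 19 (2R,6S)-2,6,10-trimethylundec-9-en-1-ol
Product: 20 (6S,10R)-11-bromo-2,6,10-trimethylundec-2-ene
Conditions: CBr4, PPh3, CH2Cl2, 0 °C
Reagents that add atoms: carbon tetrabromide, BrC(Br)(Br)Br
Why: Appel bromination replaces the primary hydroxyl under neutral conditions at the CH2 group only, leaving the neighbouring stereocenter and the trisubstituted alkene untouched.

Step 9
Reactants: 14 (2S)-2-ethenyl-6-methoxy-2,8-dimethylchromane; 20 (6S,10R)-11-bromo-2,6,10-trimethylundec-2-ene
Product: 22 (2R)-6-methoxy-2,8-dimethyl-2-[(4R,8S)-4,8,12-trimethyltridec-11-en-1-yl]chromane, via alkylborane 21 (not isolated)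
Conditions: 9-BBN-H, THF, 25 °C; then 20, NiCl2·glyme (6 mol %), trans-N,N'-dimethylcyclohexane-1,2-diamine (8 mol %), KOt-Bu, i-BuOH, dioxane, 25 °C
Reagents that add atoms: none
Why: Anti-Markovnikov hydroboration of the monosubstituted alkene followed by nickel-catalyzed alkyl–alkyl Suzuki–Miyaura coupling with the unactivated primary bromide forms C2'–C3' between two non-stereogenic CH2 carbons, and the trisubstituted alkene of 20 never meets free borane.

Step 10
Reactants: 22 (2R)-6-methoxy-2,8-dimethyl-2-[(4R,8S)-4,8,12-trimethyltridec-11-en-1-yl]chromane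
Product: 23 (2R)-2,8-dimethyl-2-[(4R,8S)-4,8,12-trimethyltridec-11-en-1-yl]chroman-6-ol (target)
Conditions: NaSEt, DMF, 140 °C, argon; aq. HCl
Reagents that add atoms: none
Why: Nucleophilic O-demethylation by thiolate attack at the methyl carbon frees the phenol, while the chroman ether cannot be attacked at its quaternary carbon and the isolated alkene is inert to thiolate.

**Compound list**
1 | 4-fluoro-3-methylanisole | COc1ccc(F)c(C)c1 | starting material
2 | N-methoxy-N-methylacetamide | CC(=O)N(C)OC | starting material
3 | (2-fluoro-5-methoxy-3-methylphenyl)lithium | COc1cc([Li])c(F)c(C)c1 | intermediate (not isolated)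
4 | 1-(2-fluoro-5-methoxy-3-methylphenyl)ethan-1-one | COc1cc(C(C)=O)c(F)c(C)c1 | intermediate
5 | {[1-(2-fluoro-5-methoxy-3-methylphenyl)ethenyl]oxy}trimethylsilane | COc1cc(C(=C)O[Si](C)(C)C)c(F)c(C)c1 | intermediate
6 | methyl pyruvate | CC(=O)C(=O)OC | starting material
7 | methyl (2S)-4-(2-fluoro-5-methoxy-3-methylphenyl)-2-methyl-4-oxo-2-[(trimethylsilyl)oxy]butanoate | C[C@](O[Si](C)(C)C)(CC(=O)c1cc(OC)cc(C)c1F)C(=O)OC | intermediate (not isolated)
8 | tetrabutylammonium alkoxide of methyl (2S)-4-(2-fluoro-5-methoxy-3-methylphenyl)-2-hydroxy-2-methyl-4-oxobutanoate | C[C@]([O-])(CC(=O)c1cc(OC)cc(C)c1F)C(=O)OC.CCCC[N+](CCCC)(CCCC)CCCC | intermediate (not isolated)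
9 | methyl (2S)-6-methoxy-2,8-dimethyl-4-oxochromane-2-carboxylate | COC(=O)[C@]1(C)CC(=O)c2cc(OC)cc(C)c2O1 | intermediate
10 | methyl (2S)-6-methoxy-2,8-dimethylchromane-2-carboxylate | COC(=O)[C@]1(C)CCc2cc(OC)cc(C)c2O1 | intermediate
11 | (2S)-6-methoxy-2,8-dimethylchromane-2-carbaldehyde | O=C[C@]1(C)CCc2cc(OC)cc(C)c2O1 | intermediate
12 | methyltriphenylphosphonium bromide | C[P+](c1ccccc1)(c1ccccc1)c1ccccc1.[Br-] | starting material
13 | methylidenetriphenyl-λ5-phosphane | C=P(c1ccccc1)(c1ccccc1)c1ccccc1 | intermediate (not isolated)
14 | (2S)-2-ethenyl-6-methoxy-2,8-dimethylchromane | C=C[C@]1(C)CCc2cc(OC)cc(C)c2O1 | intermediate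
15 | (6R)-8-bromo-2,6-dimethyloct-2-ene [(R)-citronellyl bromide] | CC(C)=CCC[C@@H](C)CCBr | starting material
16 | (2S)-3-bromo-2-methylpropan-1-ol | BrC[C@@H](C)CO | starting material
17 | [(3R)-3,7-dimethyloct-6-en-1-yl]magnesium bromide | CC(C)=CCC[C@@H](C)CC[Mg]Br | intermediate (not isolated)
18 | chloromagnesium (2S)-3-bromo-2-methylpropan-1-olate | BrC[C@@H](C)CO[Mg]Cl | intermediate (not isolated)
19 | (2R,6S)-2,6,10-trimethylundec-9-en-1-ol | CC(C)=CCC[C@@H](C)CCC[C@@H](C)CO | intermediate
20 | (6S,10R)-11-bromo-2,6,10-trimethylundec-2-ene | CC(C)=CCC[C@@H](C)CCC[C@@H](C)CBr | intermediate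
21 | 9-{2-[(2R)-6-methoxy-2,8-dimethylchroman-2-yl]ethyl}-9-borabicyclo[3.3.1]nonane | C1CC2CCCC(C1)B2CC[C@]1(C)CCc2cc(OC)cc(C)c2O1 | intermediate (not isolated)
22 | (2R)-6-methoxy-2,8-dimethyl-2-[(4R,8S)-4,8,12-trimethyltridec-11-en-1-yl]chromane | CC(C)=CCC[C@@H](C)CCC[C@@H](C)CCC[C@]1(C)CCc2cc(OC)cc(C)c2O1 | intermediate
23 | (2R)-2,8-dimethyl-2-[(4R,8S)-4,8,12-trimethyltridec-11-en-1-yl]chroman-6-ol | CC(C)=CCC[C@@H](C)CCC[C@@H](C)CCC[C@]1(C)CCc2cc(O)cc(C)c2O1 | target

**Counts**
Total steps: 10. Longest linear sequence: 8 (steps 1–6, 9, 10); steps 7 and 8 form the side-chain branch.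

**Steps most likely to fail**

1. Step 3. Process at risk: loss of enantiopurity and material through retro-aldol cleavage of the alkoxide, elimination of silanolate to an enone, or reversible base-induced opening of the chromanone ring once it has formed. The fallback sets out from 7 and comes back at 10. The aldol stage is worked up without base and 7 is isolated. Ionic hydrogenation (Et3SiH, CF3CO2H, BF3·OEt2) removes the C4 carbonyl and the silyl group to give methyl (2S)-4-(2-fluoro-5-methoxy-3-methylphenyl)-2-hydroxy-2-methylbutanoate F1, in which no β-carbonyl is left for retro-aldol or ring-opening chemistry. Base-mediated intramolecular etherification of the non-activated aryl fluoride (KN(SiMe3)2 or KOt-Bu, NMP, 100–120 °C) then closes the pyran ring and gives 10 directly; the ester has no α-hydrogen and should survive.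

2. Step 9. Process at risk: slow activation of the β-branched primary bromide, so that β-hydride elimination and protodeboronation take over. The fallback sets out from 21 and comes back at 22. The borane is oxidized (NaOH, H2O2) to 2-[(2S)-6-methoxy-2,8-dimethylchroman-2-yl]ethan-1-ol F2, which is converted (TsCl, pyridine) to 2-[(2S)-6-methoxy-2,8-dimethylchroman-2-yl]ethyl 4-methylbenzenesulfonate F3. The Grignard reagent [(2R,6S)-2,6,10-trimethylundec-9-en-1-yl]magnesium bromide F4, made from 20 and Mg in THF, is then coupled with F3 under Li2CuCl4 catalysis (THF, −20 → 20 °C) to give 22.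

3. Step 1. Process at risk: metalation at the wrong ring position or at the benzylic methyl group, and proton transfer from the acetamide to the aryllithium instead of acylation. The fallback sets out from 1 and comes back at 4. Iridium-catalyzed C–H borylation ([Ir(OMe)(cod)]2, 4,4'-di-tert-butyl-2,2'-bipyridine, bis(pinacolato)diboron, hexane, 60 °C) should select the C–H next to the small fluorine, the other two ring positions being flanked by the methoxy or the methyl group, and give 2-(2-fluoro-5-methoxy-3-methylphenyl)-4,4,5,5-tetramethyl-1,3,2-dioxaborolane F5. Acylative Suzuki–Miyaura coupling with acetyl chloride (Pd(PPh3)4, Cs2CO3, toluene, 80 °C) then gives 4.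

**Further compounds**
F1 | step 3 | methyl (2S)-4-(2-fluoro-5-methoxy-3-methylphenyl)-2-hydroxy-2-methylbutanoate | C[C@](O)(CCc1cc(OC)cc(C)c1F)C(=O)OC
F2 | step 9 | 2-[(2S)-6-methoxy-2,8-dimethylchroman-2-yl]ethan-1-ol | OCC[C@]1(C)CCc2cc(OC)cc(C)c2O1
F3 | step 9 | 2-[(2S)-6-methoxy-2,8-dimethylchroman-2-yl]ethyl 4-methylbenzenesulfonate | Cc1ccc(cc1)S(=O)(=O)OCC[C@]1(C)CCc2cc(OC)cc(C)c2O1
F4 | step 9 | [(2R,6S)-2,6,10-trimethylundec-9-en-1-yl]magnesium bromide | CC(C)=CCC[C@@H](C)CCC[C@@H](C)C[Mg]Br
F5 | step 1 | 2-(2-fluoro-5-methoxy-3-methylphenyl)-4,4,5,5-tetramethyl-1,3,2-dioxaborolane | COc1cc(B2OC(C)(C)C(C)(C)O2)c(F)c(C)c1
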